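**Retrosynthetic overview**

1. Target ⇒ diketone 20 (C8 still a ketone; C1′ is fixed last through its enolate) ⇒ nitro compound 19 (Nef) ⇒ enol 18, the dihydropyran being closed by Markovnikov addition of the syncarpic enol O–H across C3=C4 (O–C4 bond).
2. 18 ⇒ aldehyde 14 + syncarpic acid + 2-methyl-1-nitropropane (Knoevenagel condensation at C1′, then Michael addition of the nitronate as isobutyryl anion equivalent).
3. Feature: in the nine-membered ring, C8 (carrier of the exocyclic methylene, a ketone until the last step) and C5 (the CH shared with the pyran) are 1,4-related through C7–C6, and the O-bearing quaternary C4 can be one end of a C3=C4 alkene. The ring therefore holds the δ,ε-unsaturated ketone (1,5-diene) retron of an oxy-Cope rearrangement that forms C5–C6 and breaks C3–C8.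
4. Cyclononenone 12 ⇒ 3-endo-alkenyl-2-exo-vinyl-6,6-dimethylbicyclo[3.2.0]heptan-2-ol 9 ⇒ cyclopentenone–isobutylene photoadduct 3 (α-alkenylation at C3, then vinyl addition).
5. Ring order: cyclobutane (step 1, on the cyclopentenone ring) → nine-membered ring by expansion of that cyclopentane (step 5) → dihydropyran (step 9); the syncarpic ring is brought in intact.

Key step: step 5

**Remarks on the chemistry**

- Atom labels follow caryophyllane numbering (C1–C11; C1′ = pyran CH, C2′–C7′ = syncarpic ring). The acetal is carried as the diethyl acetal because 1,1-diethoxybut-2-yne is the commercial butynal acetal.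
- C8 stays a ketone until the last step: a C8 methylene would be the preferred site of hydrogen-atom transfer or protonation in the pyran closure.
- The pyran is closed by hydrogen-atom-transfer chemistry. The tethered oxygen can reach C4 only on the outer face of the E ring alkene, so electrophiles that must sit anti to the nucleophile (I+, Hg2+, PhSe+) would have to enter from the transannular face. Brønsted acid is avoided because the C8 carbonyl and C3=C4 are placed for transannular Prins closure.

**Route**

Step 1
Reactants: 1 cyclopent-2-en-1-one; 2 isobutylene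
Product: 3 (1R,5R)-6,6-dimethylbicyclo[3.2.0]heptan-2-one
Conditions: AlBr3-activated chiral oxazaborolidine (50 mol %), 2 (excess), CH2Cl2, hν (366 nm), −75 °C
Reagents that add atoms: none
Why: Chiral-Lewis-acid-catalysed enone–alkene [2+2] photocycloaddition: the bound enone is excited selectively and shielded on one face, so the cis-fused head-to-tail adduct (CMe2 on the β-carbon, the usual regiochemistry with an electron-rich alkene) should form with both bridgeheads set by the catalyst, whose enantiomer is chosen to give (1R,5R).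

Step 2
Reactants: 4 1,1-diethoxybut-2-yne
Product: 6 (E)-1,1-diethoxy-3-iodobut-2-ene, via alkenylzirconocene chloride 5 (not isolated)
Conditions: Cp2Zr(H)Cl (1.3 equiv), THF, rt; then I2, −20 °C
Reagents that add atoms: iodine, II
Why: Schwartz hydrozirconation is a syn addition that places zirconium on the less hindered, methyl-bearing alkyne carbon, and iodinolysis of the C–Zr bond goes with retention, which gives the E iodide (I trans to the acetal carbon).

Step 3
Reactants: 3 (1R,5R)-6,6-dimethylbicyclo[3.2.0]heptan-2-one; 6 (E)-1,1-diethoxy-3-iodobut-2-ene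
Product: 8 (1R,3R,5R)-3-[(E)-4,4-diethoxybut-2-en-2-yl]-6,6-dimethylbicyclo[3.2.0]heptan-2-one (alkenyl endo), via lithium dienolate 7 (not isolated)
Conditions: LiHMDS (2.2 equiv), [Pd(allyl)Cl]2/Q-Phos (cat.), THF–toluene, 0 → 22 °C; then cannulated at −78 °C into AcOH/THF
Reagents that add atoms: none
Why: Palladium-catalysed α-alkenylation of the C3 lithium enolate (retention of alkene geometry) gives a ketone that is deprotonated at once to dienolate 7, and kinetic α-protonation of 7 from the convex exo face (the endo face of C3 is screened by the cyclobutane and its endo methyl group) places the alkenyl group endo (3R) without moving the double bond into conjugation.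

Step 4
Reactants: 8 (1R,3R,5R)-3-[(E)-4,4-diethoxybut-2-en-2-yl]-6,6-dimethylbicyclo[3.2.0]heptan-2-one
Product: 9 (1R,2R,3R,5R)-3-[(E)-4,4-diethoxybut-2-en-2-yl]-2-ethenyl-6,6-dimethylbicyclo[3.2.0]heptan-2-ol (vinyl exo; OH and alkenyl endo)
Conditions: CeCl3 (anhydrous), CH2=CHMgBr, THF, −78 °C; then H2O
Reagents that add atoms: vinylmagnesium bromide, C=C[Mg]Br
Why: Organocerium 1,2-addition (Imamoto conditions) suppresses enolization of the sensitive β,γ-unsaturated ketone, and attack from the convex exo face, which is also the face anti to the endo alkenyl group, sets C2 with vinyl exo and hydroxyl endo, i.e. vinyl and alkenyl trans.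

Step 5
Reactants: 9 (1R,2R,3R,5R)-3-[(E)-4,4-diethoxybut-2-en-2-yl]-2-ethenyl-6,6-dimethylbicyclo[3.2.0]heptan-2-ol
Product: 12 (1R,3E,5R,9R)-5-(diethoxymethyl)-4,11,11-trimethylbicyclo[7.2.0]undec-3-en-8-one (cis ring fusion), via potassium alkoxide 10 (not isolated), via potassium enolate 11 (not isolated)
Conditions: KH (1.5 equiv), 18-crown-6, THF, 0 → 40 °C; then AcOH, −78 °C
Reagents that add atoms: none
Why: Deprotonation gives alkoxide 10, whose charge-accelerated [3,3]-sigmatropic shift (anionic oxy-Cope rearrangement; closest precedent: ring expansion of trans-1-vinyl-2-alkenylcycloalkanols to medium-ring enones) forms C5–C6, breaks C3–C8 and delivers the C7=C8 enolate 11, which is protonated to 12. The nine-membered ring is closed by this four-carbon expansion of the cyclopentane, the new σ bond joining the two alkene termini (C5 of the butenyl group, C6 of the vinyl group) through a six-centre chair. In that chair the two cyclopentane bonds (C8–C9 and C3–C2) are equatorial, which the trans arrangement of vinyl and alkenyl allows and which gives the E C3=C4 alkene, and the E alkene terminus carries the acetal carbon equatorially. C5 is therefore fixed by the configurations of C8 and C3 (chirality transfer) and should come out as required relative to C1; C1 is untouched and C9 stays cis at this stage. The step needs [3,3] shift over [1,3] shift or cleavage, and chair over boat: the first is secured by the dissociated potassium alkoxide and the trans-dialkenyl geometry, the second by the C4 methyl group, which would eclipse C7–H in a boat.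

Step 6
Reactants: 12 (1R,3E,5R,9R)-5-(diethoxymethyl)-4,11,11-trimethylbicyclo[7.2.0]undec-3-en-8-one
Product: 13 (1R,3E,5R,9S)-5-(diethoxymethyl)-4,11,11-trimethylbicyclo[7.2.0]undec-3-en-8-one (trans ring fusion)
Conditions: NaOMe (0.2 equiv), MeOH, 25 °C
Reagents that add atoms: none
Why: Reversible enolization towards C9 under methoxide (thermodynamic epimerization) should convert the cis-fused ketone into the trans-fused bicyclo[7.2.0]undecenone, the more stable ring fusion in the caryophyllane series, while C5 (not α to a carbonyl) and the acetal are untouched.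

Step 7
Reactants: 13 (1R,3E,5R,9S)-5-(diethoxymethyl)-4,11,11-trimethylbicyclo[7.2.0]undec-3-en-8-one
Product: 14 (1R,3E,5R,9S)-4,11,11-trimethyl-8-oxobicyclo[7.2.0]undec-3-ene-5-carbaldehyde
Conditions: PPTS (0.2 equiv), acetone–H2O (10:1), 40 °C; used at once
Reagents that add atoms: water, O
Why: Mild acid-catalysed acetal hydrolysis frees the C5 aldehyde, and PPTS is weak enough to leave alone both the C8 ketone/C3=C4 pair (transannular Prins) and the C5–H, which is now α to an aldehyde and allylic.

Step 8
Reactants: 14 (1R,3E,5R,9S)-4,11,11-trimethyl-8-oxobicyclo[7.2.0]undec-3-ene-5-carbaldehyde; 15 syncarpic acid; 16 2-methyl-1-nitropropane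
Product: 18 enol form of 6-{3-methyl-2-nitro-1-[(1R,3E,5S,9S)-4,11,11-trimethyl-8-oxobicyclo[7.2.0]undec-3-en-5-yl]butyl}-2,2,4,4-tetramethylcyclohexane-1,3,5-trione (epimers at C1′ and at the nitro carbon), via alkylidene trione 17 (not isolated)
Conditions: 15 (1.0 equiv), Et3N (0.1 equiv), 4 Å MS, CH2Cl2, 0 °C; then 16 (5 equiv), DBU (1.5 equiv), −20 → 0 °C
Reagents that add atoms: none
Why: Knoevenagel condensation of the aldehyde with the strongly C–H acidic trione (tertiary amine, so that no enamine of the α-stereogenic aldehyde can form) gives alkylidene 17, which is trapped in the same flask by Michael addition of the nitronate of 16 before it can tautomerize towards C5; C1′ and the nitro carbon form as mixtures, which is harmless because the first is reset in step 11 and the second becomes the carbonyl carbon in step 10.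

Step 9
Reactants: 18 enol form of the C1′ nitroalkyl syncarpic acid adduct
Product: 19 (1R,4R,5S,9S)-configured dihydropyran (O–C4 closed; pyran trans-fused to the nine-membered ring; C8 ketone; CH(NO2)CH(CH3)2 at C1′; epimers at C1′ and the nitro carbon)
Conditions: Co(salen) catalyst (5 mol %), N-fluoro-2,4,6-trimethylpyridinium tetrafluoroborate (2 equiv), PhSiH3 (2 equiv), PhCF3, 0 °C → rt
Reagents that add atoms: none
Why: Cobalt-hydride hydrogen-atom transfer to C3 gives the tertiary C4 radical, which is oxidized (radical–polar crossover, Markovnikov hydroalkoxylation of an unactivated alkene) and captured by the enol oxygen in a 6-exo closure; C4 should be set in a chair-like closure in which the two nine-ring bonds (C4–C3 and C5–C6) are equatorial and the methyl group is axial, i.e. trans to H5, while the neutral conditions spare the C8 ketone and the nitro group keeps the side chain from closing to a furan.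

Step 10
Reactants: 19 nitro dihydropyran
Product: 20 (1R,4R,5S,9S)-configured diketone (isobutyryl at C1′, C8 ketone; C1′ epimers)
Conditions: K2CO3, 30 % aq. H2O2, MeOH, 0 °C → rt
Reagents that add atoms: hydrogen peroxide, OO
Why: Nef reaction of the secondary nitronate with alkaline hydrogen peroxide gives the isobutyryl ketone, and no C=C bond other than the vinylogous ester is present for the oxidant to attack.

Step 11
Reactants: 20 diketone
Product: 23 target (1R,4R,5S,9S,1′R), via diketone potassium enolate 21 (not isolated), via methylenated potassium enolate 22 (not isolated)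
Conditions: KHMDS (1.05 equiv), THF, −78 °C; Ph3P=CH2 (from Ph3PCH3Br and KHMDS, 3 equiv), −78 → 40 °C; then AcOH, −78 °C
Reagents that add atoms: methyltriphenylphosphonium bromide, C[P+](c1ccccc1)(c1ccccc1)c1ccccc1.[Br-]
Why: The most acidic proton (C1′–H) is removed first, so the isobutyryl group is stored as its extended enolate while the ylide methylenates the only reactive ketone, C8 (Wittig reaction; C5′ lies between two quaternary carbons and C7′ is a vinylogous ester), and kinetic protonation of the enolate at C1′ from the face opposite the axial C4 methyl group places the isobutyryl group cis to that methyl (1′R).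

**Compound list**

1 | cyclopent-2-en-1-one | O=C1C=CCC1 | starting material
2 | isobutylene | C=C(C)C | starting material
3 | (1R,5R)-6,6-dimethylbicyclo[3.2.0]heptan-2-one | O=C1CC[C@@H]2[C@H]1CC2(C)C | intermediate
4 | 1,1-diethoxybut-2-yne | CC#CC(OCC)OCC | starting material
5 | [(E)-4,4-diethoxybut-2-en-2-yl]zirconocene chloride (Cp drawn σ-bonded) | CCOC(OCC)/C=C(\C)[Zr](Cl)(C1C=CC=C1)C1C=CC=C1 | intermediate
6 | (E)-1,1-diethoxy-3-iodobut-2-ene | CCOC(OCC)/C=C(\C)I | intermediate
7 | lithium (1R,5R)-3-[(E)-4,4-diethoxybut-2-en-2-yl]-6,6-dimethylbicyclo[3.2.0]hept-2-en-2-olate | [Li+].[O-]C1=C(/C(C)=C/C(OCC)OCC)C[C@@H]2[C@H]1CC2(C)C | intermediate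
8 | (1R,3R,5R)-3-[(E)-4,4-diethoxybut-2-en-2-yl]-6,6-dimethylbicyclo[3.2.0]heptan-2-one | O=C1[C@@H](/C(C)=C/C(OCC)OCC)C[C@@H]2[C@H]1CC2(C)C | intermediate
9 | (1R,2R,3R,5R)-3-[(E)-4,4-diethoxybut-2-en-2-yl]-2-ethenyl-6,6-dimethylbicyclo[3.2.0]heptan-2-ol | C=C[C@]1(O)[C@@H](/C(C)=C/C(OCC)OCC)C[C@@H]2[C@H]1CC2(C)C | intermediate
10 | potassium alkoxide of 9 | [K+].C=C[C@]1([O-])[C@@H](/C(C)=C/C(OCC)OCC)C[C@@H]2[C@H]1CC2(C)C | intermediate
11 | potassium C7=C8 enolate of 12 | [K+].[O-]/C1=C\C[C@@H](C(OCC)OCC)/C(C)=C/C[C@@H]2[C@H]1CC2(C)C | intermediate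
12 | (1R,3E,5R,9R)-5-(diethoxymethyl)-4,11,11-trimethylbicyclo[7.2.0]undec-3-en-8-one (cis-fused) | O=C1CC[C@@H](C(OCC)OCC)/C(C)=C/C[C@@H]2[C@H]1CC2(C)C | intermediate
13 | (1R,3E,5R,9S)-5-(diethoxymethyl)-4,11,11-trimethylbicyclo[7.2.0]undec-3-en-8-one (trans-fused) | O=C1CC[C@@H](C(OCC)OCC)/C(C)=C/C[C@@H]2[C@@H]1CC2(C)C | intermediate
14 | (1R,3E,5R,9S)-4,11,11-trimethyl-8-oxobicyclo[7.2.0]undec-3-ene-5-carbaldehyde | O=C1CC[C@@H](C=O)/C(C)=C/C[C@@H]2[C@@H]1CC2(C)C | intermediate
15 | syncarpic acid (2,2,4,4-tetramethylcyclohexane-1,3,5-trione) | CC1(C)C(=O)CC(=O)C(C)(C)C1=O | starting material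
16 | 2-methyl-1-nitropropane | CC(C)C[N+](=O)[O-] | starting material
17 | 6-{[(1R,3E,5S,9S)-4,11,11-trimethyl-8-oxobicyclo[7.2.0]undec-3-en-5-yl]methylidene}-2,2,4,4-tetramethylcyclohexane-1,3,5-trione | O=C1CC[C@@H](C=C3C(=O)C(C)(C)C(=O)C(C)(C)C3=O)/C(C)=C/C[C@@H]2[C@@H]1CC2(C)C | intermediate
18 | enol form of the Michael adduct of 17 and 16 (C5 S; C1′ and nitro carbon as epimer mixtures) | O=C1CC[C@@H](C(C(C(C)C)[N+](=O)[O-])C3=C(O)C(C)(C)C(=O)C(C)(C)C3=O)/C(C)=C/C[C@@H]2[C@@H]1CC2(C)C | intermediate
19 | nitro dihydropyran (1R,4R,5S,9S; C8 ketone; C1′ and nitro carbon as epimer mixtures) | O=C1CC[C@H]2C(C(C(C)C)[N+](=O)[O-])C3=C(O[C@]2(C)CC[C@@H]2[C@@H]1CC2(C)C)C(C)(C)C(=O)C(C)(C)C3=O | intermediate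
20 | C8-oxo diketone (1R,4R,5S,9S; isobutyryl at C1′; C1′ epimers) | O=C1CC[C@H]2C(C(=O)C(C)C)C3=C(O[C@]2(C)CC[C@@H]2[C@@H]1CC2(C)C)C(C)(C)C(=O)C(C)(C)C3=O | intermediate
21 | potassium C1′ enolate of 20 | [K+].O=C1CC[C@H]2C(=C([O-])C(C)C)C3=C(O[C@]2(C)CC[C@@H]2[C@@H]1CC2(C)C)C(C)(C)C(=O)C(C)(C)C3=O | intermediate
22 | potassium C1′ enolate of 23 | [K+].C=C1CC[C@H]2C(=C([O-])C(C)C)C3=C(O[C@]2(C)CC[C@@H]2[C@@H]1CC2(C)C)C(C)(C)C(=O)C(C)(C)C3=O | intermediate
23 | target | C=C1CC[C@H]2[C@@H](C(=O)C(C)C)C3=C(O[C@]2(C)CC[C@@H]2[C@@H]1CC2(C)C)C(C)(C)C(=O)C(C)(C)C3=O | target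

**Step count**

Total: 11 steps. Longest linear sequence: 10 steps (steps 1, 3–11; step 2 is a side branch).

**Steps most likely to fail**

1. Step 9. The capture of the C4 cation equivalent may show poor facial selectivity (cis instead of trans pyran fusion), the N–F oxidant may fluorinate the enol at C2′, and a transannular hydrogen shift may move the radical away from C4. Fallback from 18: a palladium(II)-catalysed aerobic Wacker-type cyclization [Pd(TFA)2, pyridine, O2, toluene, 80 °C] adds the enol oxygen and palladium syn across the exposed face of C3=C4, and β-hydride elimination towards C2 would give the 2,3-dehydro dihydropyran F1. Diimide (potassium azodicarboxylate, AcOH, MeOH, rt) would then saturate the disubstituted C2=C3 bond and return to the route at 19.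

2. Step 8. C5 may epimerize, either by enolization of the β,γ-unsaturated aldehyde 14 or by γ-deprotonation of alkylidene 17 to the extended dienol; a second molecule of 15 may also add to 17. Fallback from 13, which avoids the free aldehyde: the trimethylsilyl enol ether of syncarpic acid F2 (from 15, TMSCl, Et3N) would be added to acetal 13 under TMSOTf catalysis at −78 °C (Mukaiyama-type addition to the oxocarbenium ion) to give the β-ethoxy adduct F3. Treatment of F3 with DBU and excess 16 would release the alkylidene by loss of ethoxide only in the presence of the nitronate, and return to the route at 18.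

3. Step 3. Dienolate 7 may lose ethoxide from the acetal (vinylogous β-elimination) at room temperature, the protonation may show poor facial selectivity, and the endo ketone may epimerize or conjugate on handling. Fallback from 3, which sets C3 by a stereospecific anti epoxide opening:
   - Condensation with TsNHNH2 would give the tosylhydrazone F4, and a Shapiro reaction (n-BuLi, TMEDA; H2O) the alkene F5.
   - mCPBA would epoxidize the convex face to the exo-epoxide F6.
   - The alkenylmagnesium chloride F7 (from 6 and i-PrMgCl·LiCl) would open F6 at C3 under CuI catalysis from the endo face to the trans alcohol F8 (alkenyl endo, OH exo). Approach on this face is hindered, so the opening may be slow.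
   - Dess–Martin oxidation of F8 would return to the route at 8.

**Further compounds**

F1 | step 9 | 2,3-dehydro analogue of 19 (C2=C3 alkene, pyran closed) | O=C1CC[C@H]2C(C(C(C)C)[N+](=O)[O-])C3=C(O[C@]2(C)C=C[C@@H]2[C@@H]1CC2(C)C)C(C)(C)C(=O)C(C)(C)C3=O
F2 | step 8 | 4,4,6,6-tetramethyl-3-(trimethylsilyloxy)cyclohex-2-ene-1,5-dione | C[Si](C)(C)OC1=CC(=O)C(C)(C)C(=O)C1(C)C
F3 | step 8 | enol form of the C1′-ethoxy adduct of 13 and syncarpic acid (C1′ epimers) | O=C1CC[C@@H](C(OCC)C3=C(O)C(C)(C)C(=O)C(C)(C)C3=O)/C(C)=C/C[C@@H]2[C@@H]1CC2(C)C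
F4 | step 3 | tosylhydrazone of 3 | Cc1ccc(cc1)S(=O)(=O)NN=C1CC[C@@H]2[C@H]1CC2(C)C
F5 | step 3 | (1S,5R)-6,6-dimethylbicyclo[3.2.0]hept-2-ene (cis-fused, from 3) | C1=CC[C@@H]2[C@H]1CC2(C)C
F6 | step 3 | exo-2,3-epoxy-6,6-dimethylbicyclo[3.2.0]heptane | [C@@H]12O[C@@H]1C[C@@H]1[C@H]2CC1(C)C
F7 | step 3 | [(E)-4,4-diethoxybut-2-en-2-yl]magnesium chloride | CCOC(OCC)/C=C(\C)[Mg]Cl
F8 | step 3 | 3-endo-[(E)-4,4-diethoxybut-2-en-2-yl]-6,6-dimethylbicyclo[3.2.0]heptan-2-exo-ol | O[C@@H]1[C@@H](/C(C)=C/C(OCC)OCC)C[C@@H]2[C@H]1CC2(C)C
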